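**Retrosynthetic overview**
- The chain is numbered C1 (on ring A, the methoxy-phenol ring) to C14 (on ring B, the resorcinol ring). The last step is acid removal of three MOM ethers, and the ring A methyl ether is carried from the start.
- Key disconnection C13–C14: a crossed aldol (Claisen–Schmidt) condensation joins a ring A methyl ketone (C1–C13, E-alkene in place) to 3,5-bis(methoxymethoxy)benzaldehyde (C14 and ring B). The enone C=C and the C12 carbonyl are then removed by conjugate reduction and Wolff–Kishner reduction.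
- The methyl ketone comes from acetoacetic ester alkylation (C10–C11) of an E-allylic bromide, whose C8=C9 geometry is set by a Horner–Wadsworth–Emmons olefination of the C1–C8 aldehyde.
- The C1–C8 aldehyde comes from a Wittig reaction (C1=C2) of 3-methoxy-5-(methoxymethoxy)benzaldehyde with a seven-carbon carboxy ylide, then hydrogenation and redox adjustment.
- No ring is formed: both benzene rings are bought as 3,5-dioxygenated benzaldehydes.

Assumption: the target has no stereocentre, so the only stereochemical element to deliver is the E geometry of the C8=C9 alkene.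

**Route**

Step 1
Reactants: 1 3,5-dimethoxybenzaldehyde
Product: 2 3-hydroxy-5-methoxybenzaldehyde
Conditions: NaSEt (2 equiv), DMF, 150 °C; then aq HCl
Reagents that add atoms: none
Why: Thiolate SN2 O-demethylation of an aryl methyl ether stops at the mono-phenol because the phenoxide formed first deactivates the ring toward a second cleavage.

Step 2
Reactants: 2 3-hydroxy-5-methoxybenzaldehyde
Product: 3 3-methoxy-5-(methoxymethoxy)benzaldehyde
Conditions: MOMCl, iPr2NEt, CH2Cl2, 0 °C → rt
Reagents that add atoms: chloromethyl methyl ether (MOMCl), COCCl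
Why: Base-mediated O-alkylation of the phenol (MOM protection) gives an acetal that survives all later basic, hydride and hydrazine steps and is removed by acid at the end.

Step 3
Reactants: 3 3-methoxy-5-(methoxymethoxy)benzaldehyde; 4 (6-carboxyhexyl)triphenylphosphonium bromide
Product: 6 8-[3-methoxy-5-(methoxymethoxy)phenyl]oct-7-enoic acid (Z/E mixture), via phosphonium ylide 5 (not isolated)
Conditions: 4, KOtBu (2.2 equiv), THF, 0 °C; then 3, 0 °C → rt; then aq HCl to pH 4 at 0 °C
Reagents that add atoms: none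
Why: Wittig olefination of a non-enolisable aryl aldehyde with an unstabilised ylide is dependable, and the Z/E mixture is irrelevant because the alkene is hydrogenated next.

Step 4
Reactants: 6 8-[3-methoxy-5-(methoxymethoxy)phenyl]oct-7-enoic acid (Z/E mixture)
Product: 7 8-[3-methoxy-5-(methoxymethoxy)phenyl]octanoic acid
Conditions: H2 (1 atm), 10% Pd/C, EtOAc, rt
Reagents that add atoms: none
Why: Heterogeneous catalytic hydrogenation saturates the styrene-type alkene while the aryl ethers, the MOM acetal and the acid are inert.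

Step 5
Reactants: 7 8-[3-methoxy-5-(methoxymethoxy)phenyl]octanoic acid
Product: 8 8-[3-methoxy-5-(methoxymethoxy)phenyl]octan-1-ol
Conditions: LiAlH4, THF, 0 °C → rt; then H2O, aq NaOH
Reagents that add atoms: none
Why: Hydride reduction of a carboxylic acid to the primary alcohol is clean here because nothing else in the molecule is reducible by LiAlH4.

Step 6
Reactants: 8 8-[3-methoxy-5-(methoxymethoxy)phenyl]octan-1-ol
Product: 9 8-[3-methoxy-5-(methoxymethoxy)phenyl]octanal
Conditions: Dess–Martin periodinane, CH2Cl2, rt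
Reagents that add atoms: none
Why: Dess–Martin oxidation stops at the aldehyde under near-neutral conditions that leave the MOM acetal and the electron-rich ring untouched.

Step 7
Reactants: 9 8-[3-methoxy-5-(methoxymethoxy)phenyl]octanal; 10 triethyl phosphonoacetate
Product: 12 ethyl (2E)-10-[3-methoxy-5-(methoxymethoxy)phenyl]dec-2-enoate, via phosphonate carbanion 11 (not isolated)
Conditions: 10, NaH, THF, 0 °C; then 9, 0 °C → rt
Reagents that add atoms: none
Why: The Horner–Wadsworth–Emmons reaction of a stabilised phosphonate anion gives the E-enoate (typically above 95:5, minor Z isomer removed by chromatography), which fixes the E geometry of the future C8=C9 alkene.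

Step 8
Reactants: 12 ethyl (2E)-10-[3-methoxy-5-(methoxymethoxy)phenyl]dec-2-enoate
Product: 13 (2E)-10-[3-methoxy-5-(methoxymethoxy)phenyl]dec-2-en-1-ol
Conditions: iBu2AlH (2.5 equiv), CH2Cl2, −78 °C → 0 °C; then aq potassium sodium tartrate
Reagents that add atoms: none
Why: iBu2AlH reduces the enoate 1,2 to the allylic alcohol without touching the alkene or its geometry.

Step 9
Reactants: 13 (2E)-10-[3-methoxy-5-(methoxymethoxy)phenyl]dec-2-en-1-ol
Product: 14 1-[(8E)-10-bromodec-8-en-1-yl]-3-methoxy-5-(methoxymethoxy)benzene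
Conditions: CBr4, PPh3, CH2Cl2, 0 °C
Reagents that add atoms: carbon tetrabromide, BrC(Br)(Br)Br
Why: The Appel reaction converts the primary allylic alcohol to the bromide by SN2 displacement under neutral conditions, without allylic transposition or loss of E geometry.

Step 10
Reactants: 14 1-[(8E)-10-bromodec-8-en-1-yl]-3-methoxy-5-(methoxymethoxy)benzene; 15 ethyl acetoacetate
Product: 17 ethyl (4E)-2-acetyl-12-[3-methoxy-5-(methoxymethoxy)phenyl]dodec-4-enoate (racemic), via sodium enolate 16 (not isolated)
Conditions: 15 (2 equiv), NaH (1.8 equiv), THF, 0 °C; then 14, rt → 50 °C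
Reagents that add atoms: none
Why: In this acetoacetic ester alkylation the soft β-keto ester enolate attacks the primary allylic bromide by SN2 at carbon, excess enolate suppresses dialkylation, and the new C2 stereocentre is racemic and is erased in the next step.

Step 11
Reactants: 17 ethyl (4E)-2-acetyl-12-[3-methoxy-5-(methoxymethoxy)phenyl]dodec-4-enoate (racemic)
Product: 19 (5E)-13-[3-methoxy-5-(methoxymethoxy)phenyl]tridec-5-en-2-one, via β-keto acid 18 (not isolated)
Conditions: LiCl, H2O, DMSO, 150 °C
Reagents that add atoms: none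
Why: Krapcho dealkoxycarbonylation (salt-assisted ester cleavage, then decarboxylation of the β-keto acid) gives the methyl ketone under neutral conditions that spare the MOM acetal and the E-alkene.

Step 12
Reactants: 20 3,5-dihydroxybenzaldehyde
Product: 21 3,5-bis(methoxymethoxy)benzaldehyde
Conditions: MOMCl (2.5 equiv), iPr2NEt (3 equiv), DMF, 0 °C → rt
Reagents that add atoms: chloromethyl methyl ether (MOMCl), COCCl
Why: Double O-alkylation of the two phenols (MOM protection) gives a base-stable, non-enolisable aldehyde for the aldol step.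

Step 13
Reactants: 19 (5E)-13-[3-methoxy-5-(methoxymethoxy)phenyl]tridec-5-en-2-one; 21 3,5-bis(methoxymethoxy)benzaldehyde
Product: 23 (1E,6E)-1-[3,5-bis(methoxymethoxy)phenyl]-14-[3-methoxy-5-(methoxymethoxy)phenyl]tetradeca-1,6-dien-3-one, via β-hydroxy ketone 22 (not isolated)
Conditions: 19 (1.0 equiv), 21 (1.1 equiv), 10% aq NaOH, EtOH–THF, rt
Reagents that add atoms: none
Why: In this Claisen–Schmidt (crossed aldol) condensation the aldehyde cannot enolise, the ketone reacts on its methyl side because only that aldol dehydrates readily, and E1cB loss of water gives the conjugated E-enone while the remote C8=C9 alkene has no acidic allylic hydrogen.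

Step 14
Reactants: 23 (1E,6E)-1-[3,5-bis(methoxymethoxy)phenyl]-14-[3-methoxy-5-(methoxymethoxy)phenyl]tetradeca-1,6-dien-3-one
Product: 24 (6E)-1-[3,5-bis(methoxymethoxy)phenyl]-14-[3-methoxy-5-(methoxymethoxy)phenyl]tetradec-6-en-3-one
Conditions: [(Ph3P)CuH]6 (0.4 equiv), H2O (5 equiv), degassed toluene, rt, under Ar
Reagents that add atoms: none
Why: Conjugate (1,4) hydride reduction with Stryker's reagent attacks only the electron-poor enone alkene, and water protonates the copper enolate, so the isolated E-alkene and the ketone are kept.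

Step 15
Reactants: 24 (6E)-1-[3,5-bis(methoxymethoxy)phenyl]-14-[3-methoxy-5-(methoxymethoxy)phenyl]tetradec-6-en-3-one
Product: 26 1-[(8E)-14-[3,5-bis(methoxymethoxy)phenyl]tetradec-8-en-1-yl]-3-methoxy-5-(methoxymethoxy)benzene, via hydrazone 25 (not isolated)
Conditions: N2H4·H2O, KOH, diethylene glycol, 130 °C then 200 °C, under N2
Reagents that add atoms: none
Why: Wolff–Kishner reduction (Huang-Minlon procedure) turns the dialkyl ketone into CH2 through its hydrazone, and the aryl ethers, MOM acetals and the isolated, non-conjugated E-alkene are stable to hot base when air is excluded.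

Step 16
Reactants: 26 1-[(8E)-14-[3,5-bis(methoxymethoxy)phenyl]tetradec-8-en-1-yl]-3-methoxy-5-(methoxymethoxy)benzene
Product: 27 5-[(6E)-14-(3-hydroxy-5-methoxyphenyl)tetradec-6-en-1-yl]benzene-1,3-diol
Conditions: HCl (3 M aq), MeOH, 50 °C
Reagents that add atoms: none
Why: Acid-catalysed acetal cleavage (transacetalisation to methanol) removes the three MOM groups, while the aryl methyl ether and the isolated E-alkene are inert to dilute acid.

**Compound list**

1 | 3,5-dimethoxybenzaldehyde | COc1cc(C=O)cc(OC)c1 | starting material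
2 | 3-hydroxy-5-methoxybenzaldehyde | COc1cc(O)cc(C=O)c1 | intermediate
3 | 3-methoxy-5-(methoxymethoxy)benzaldehyde | COCOc1cc(OC)cc(C=O)c1 | intermediate
4 | (6-carboxyhexyl)triphenylphosphonium bromide | OC(=O)CCCCCC[P+](c1ccccc1)(c1ccccc1)c1ccccc1.[Br-] | starting material
5 | potassium 7-(triphenylphosphoranylidene)heptanoate (ylide) | [K+].[O-]C(=O)CCCCCC=P(c1ccccc1)(c1ccccc1)c1ccccc1 | intermediate (not isolated)
6 | 8-[3-methoxy-5-(methoxymethoxy)phenyl]oct-7-enoic acid (Z/E mixture, geometry not defined) | COCOc1cc(OC)cc(C=CCCCCCC(=O)O)c1 | intermediate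
7 | 8-[3-methoxy-5-(methoxymethoxy)phenyl]octanoic acid | COCOc1cc(OC)cc(CCCCCCCC(=O)O)c1 | intermediate
8 | 8-[3-methoxy-5-(methoxymethoxy)phenyl]octan-1-ol | COCOc1cc(OC)cc(CCCCCCCCO)c1 | intermediate
9 | 8-[3-methoxy-5-(methoxymethoxy)phenyl]octanal | COCOc1cc(OC)cc(CCCCCCCC=O)c1 | intermediate
10 | triethyl phosphonoacetate | CCOC(=O)CP(=O)(OCC)OCC | starting material
11 | sodium salt of triethyl phosphonoacetate (phosphonate carbanion) | [Na+].CCOC(=O)[CH-]P(=O)(OCC)OCC | intermediate (not isolated)
12 | ethyl (2E)-10-[3-methoxy-5-(methoxymethoxy)phenyl]dec-2-enoate | COCOc1cc(OC)cc(CCCCCCC/C=C/C(=O)OCC)c1 | intermediate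
13 | (2E)-10-[3-methoxy-5-(methoxymethoxy)phenyl]dec-2-en-1-ol | COCOc1cc(OC)cc(CCCCCCC/C=C/CO)c1 | intermediate
14 | 1-[(8E)-10-bromodec-8-en-1-yl]-3-methoxy-5-(methoxymethoxy)benzene | COCOc1cc(OC)cc(CCCCCCC/C=C/CBr)c1 | intermediate
15 | ethyl acetoacetate | CCOC(=O)CC(C)=O | starting material
16 | sodium enolate of ethyl acetoacetate | [Na+].CCOC(=O)[CH-]C(C)=O | intermediate (not isolated)
17 | ethyl (4E)-2-acetyl-12-[3-methoxy-5-(methoxymethoxy)phenyl]dodec-4-enoate (racemic at C2) | COCOc1cc(OC)cc(CCCCCCC/C=C/CC(C(C)=O)C(=O)OCC)c1 | intermediate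
18 | (4E)-2-acetyl-12-[3-methoxy-5-(methoxymethoxy)phenyl]dodec-4-enoic acid (racemic) | COCOc1cc(OC)cc(CCCCCCC/C=C/CC(C(C)=O)C(=O)O)c1 | intermediate (not isolated)
19 | (5E)-13-[3-methoxy-5-(methoxymethoxy)phenyl]tridec-5-en-2-one | COCOc1cc(OC)cc(CCCCCCC/C=C/CCC(C)=O)c1 | intermediate
20 | 3,5-dihydroxybenzaldehyde | O=Cc1cc(O)cc(O)c1 | starting material
21 | 3,5-bis(methoxymethoxy)benzaldehyde | COCOc1cc(OCOC)cc(C=O)c1 | intermediate
22 | (6E)-1-[3,5-bis(methoxymethoxy)phenyl]-1-hydroxy-14-[3-methoxy-5-(methoxymethoxy)phenyl]tetradec-6-en-3-one (racemic) | COCOc1cc(OC)cc(CCCCCCC/C=C/CCC(=O)CC(O)c2cc(OCOC)cc(OCOC)c2)c1 | intermediate (not isolated)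
23 | (1E,6E)-1-[3,5-bis(methoxymethoxy)phenyl]-14-[3-methoxy-5-(methoxymethoxy)phenyl]tetradeca-1,6-dien-3-one | COCOc1cc(OC)cc(CCCCCCC/C=C/CCC(=O)/C=C/c2cc(OCOC)cc(OCOC)c2)c1 | intermediate
24 | (6E)-1-[3,5-bis(methoxymethoxy)phenyl]-14-[3-methoxy-5-(methoxymethoxy)phenyl]tetradec-6-en-3-one | COCOc1cc(OC)cc(CCCCCCC/C=C/CCC(=O)CCc2cc(OCOC)cc(OCOC)c2)c1 | intermediate
25 | hydrazone of 24 (C=N geometry not defined) | COCOc1cc(OC)cc(CCCCCCC/C=C/CCC(=NN)CCc2cc(OCOC)cc(OCOC)c2)c1 | intermediate (not isolated)
26 | 1-[(8E)-14-[3,5-bis(methoxymethoxy)phenyl]tetradec-8-en-1-yl]-3-methoxy-5-(methoxymethoxy)benzene | COCOc1cc(OC)cc(CCCCCCC/C=C/CCCCCc2cc(OCOC)cc(OCOC)c2)c1 | intermediate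
27 | 5-[(6E)-14-(3-hydroxy-5-methoxyphenyl)tetradec-6-en-1-yl]benzene-1,3-diol | COc1cc(O)cc(CCCCCCC/C=C/CCCCCc2cc(O)cc(O)c2)c1 | target

**Step count and risks**

Total steps: 16. Longest linear sequence: 15 (steps 1–11 and 13–16, from compound 1). Step 12 is the one-step branch that makes the ring B aldehyde.

The three steps most likely to fail:

Step 13, the Claisen–Schmidt condensation. The risks are attack on the methylene side of the ketone, a second condensation, or Michael addition of enolate to the product. The fallback sets out from bromide 14 and comes back at enone 23. The dianion of dimethyl (2-oxopropyl)phosphonate (NaH, then n-BuLi, THF, 0 °C) is alkylated at its terminal carbon by 14 to give dimethyl {(5E)-13-[3-methoxy-5-(methoxymethoxy)phenyl]-2-oxotridec-5-en-1-yl}phosphonate F1. Horner–Wadsworth–Emmons olefination of aldehyde 21 with F1 (LiCl, DBU, MeCN, rt) then forms the same C13=C14 bond with unambiguous regiochemistry and E geometry, giving 23.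

Step 14, the conjugate reduction. The risks are an air-sensitive reagent, incomplete conversion, or 1,2-reduction. The fallback sets out from enone 23 and comes back at ketone 24. Luche reduction (NaBH4, CeCl3·7H2O, MeOH, 0 °C) gives the allylic alcohol (1E,6E)-1-[3,5-bis(methoxymethoxy)phenyl]-14-[3-methoxy-5-(methoxymethoxy)phenyl]tetradeca-1,6-dien-3-ol F2. A ruthenium-catalysed redox isomerisation of this allylic alcohol (Cp*RuCl(PPh3)2 cat., KOtBu cat., toluene, rt) moves the hydrogen from the carbinol carbon to the neighbouring alkene and gives the saturated ketone 24. The isolated C8=C9 alkene has no hydroxyl to bind the catalyst and is left alone.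

Step 15, the Wolff–Kishner reduction. The risks are partial cleavage of the aryl methyl ether in hot KOH, or diimide reduction of the alkene if air gets in. The fallback sets out from ketone 24 and comes back at 26. NaBH4 (MeOH, 0 °C) gives the secondary alcohol (6E)-1-[3,5-bis(methoxymethoxy)phenyl]-14-[3-methoxy-5-(methoxymethoxy)phenyl]tetradec-6-en-3-ol F3. NaH, CS2, then MeI (THF, 0 °C → rt) converts it to the xanthate O-{(6E)-1-[3,5-bis(methoxymethoxy)phenyl]-14-[3-methoxy-5-(methoxymethoxy)phenyl]tetradec-6-en-3-yl} S-methyl carbonodithioate F4. Barton–McCombie deoxygenation (Bu3SnH, AIBN, toluene, 110 °C) then gives 26. The secondary radical is a pent-4-enyl radical, whose cyclisation onto the C8=C9 alkene is too slow to compete with hydrogen transfer from the tin hydride.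

**Further compounds**

F1 | step 13 | dimethyl {(5E)-13-[3-methoxy-5-(methoxymethoxy)phenyl]-2-oxotridec-5-en-1-yl}phosphonate | COCOc1cc(OC)cc(CCCCCCC/C=C/CCC(=O)CP(=O)(OC)OC)c1
F2 | step 14 | (1E,6E)-1-[3,5-bis(methoxymethoxy)phenyl]-14-[3-methoxy-5-(methoxymethoxy)phenyl]tetradeca-1,6-dien-3-ol (racemic) | COCOc1cc(OC)cc(CCCCCCC/C=C/CCC(O)/C=C/c2cc(OCOC)cc(OCOC)c2)c1
F3 | step 15 | (6E)-1-[3,5-bis(methoxymethoxy)phenyl]-14-[3-methoxy-5-(methoxymethoxy)phenyl]tetradec-6-en-3-ol (racemic) | COCOc1cc(OC)cc(CCCCCCC/C=C/CCC(O)CCc2cc(OCOC)cc(OCOC)c2)c1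
F4 | step 15 | O-{(6E)-1-[3,5-bis(methoxymethoxy)phenyl]-14-[3-methoxy-5-(methoxymethoxy)phenyl]tetradec-6-en-3-yl} S-methyl carbonodithioate (racemic) | COCOc1cc(OC)cc(CCCCCCC/C=C/CCC(OC(=S)SC)CCc2cc(OCOC)cc(OCOC)c2)c1
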